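**Plan**

1. Retrosynthetic cuts, in order: the two aryl O–Si bonds; the C–C bond between the carbinol carbon and its CH2 neighbour, giving a furan-terminated (2E,6E)-enal and an (R)-α-boryl β-methallyl arene; in the arene half, the bond from the boron-bearing carbon to the isopropenyl carbon and the para C–O bond of the ring; in the enal half, the furan ring and the propargylic CH2–C(sp) bond to 8-bromogeranyl acetate.
2. Enabling feature: the acyclic array O–CH(carbinol)–CH2–C(CH3)=CH–CH2Ar, a homoallylic alcohol whose alkene lies one CH2 away from the carbinol carbon. It is the retron of an allyl transfer from boron with allylic transposition; the benzene-1,4-diol ring and the furan ring are spectators.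
3. Forward order: phenol → para-quinone → bis-silyl hydroquinone → 2-arylethyl carbamate → (R)-allylboronate (steps 1–5); geranyl acetate → 8-bromide → enyne diol → furan ring (5-endo O-attack on the alkyne, then dehydration) → enal (steps 6–12); union in step 13, desilylation in step 14.
4. Stereochemistry: the only stereocentre comes from (−)-sparteine-directed lithiation (C–Li → C–B, then invertive 1,2-migration) and is relayed from C–B to C–O through the chair allyl transfer.
5. Alkene geometry: the 6E and 10E alkenes come from geranyl acetate and its E-selective allylic oxidation; the 2E alkene is created in step 13.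

Key step: step 13

Assumption: both phenols are carried as tert-butyldimethylsilyl ethers from step 2 to step 14, and 1, 8, 12, 15, 16 and (−)-sparteine are taken as commercial.

**Route**

Step 1
Reactants: 1 2-allyl-6-methylphenol
Product: 2 2-allyl-6-methyl-1,4-benzoquinone
Conditions: Co(salen) [N,N′-bis(salicylidene)ethylenediaminocobalt, divalent cobalt, 10 mol %], O2 (1 atm), DMF, rt
Reagents that add atoms: dioxygen O=O
Why: Cobalt–salen catalysed aerobic oxidation of a 2,6-disubstituted phenol should give the para-quinone, because the phenoxyl radical is blocked at both ortho carbons and is oxygenated at the free para carbon.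

Step 2
Reactants: 2 2-allyl-6-methyl-1,4-benzoquinone
Product: 4 2-allyl-6-methylbenzene-1,4-diol bis(tert-butyldimethylsilyl) ether, via hydroquinone 3 (not isolated)
Conditions: Na2S2O4, Et2O/H2O, rt; crude 3, TBSCl, imidazole, DMF, 40 °C
Reagents that add atoms: tert-butyldimethylsilyl chloride CC(C)(C)[Si](C)(C)Cl
Why: Dithionite reduction of the quinone followed by silyl ether formation on both phenols should mask the air-sensitive hydroquinone in a form that tolerates organolithium reagents and is removed by fluoride.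

Step 3
Reactants: 4 2-allyl-6-methylbenzene-1,4-diol bis(tert-butyldimethylsilyl) ether
Product: 6 2-[2,5-bis(tert-butyldimethylsilyloxy)-3-methylphenyl]ethanol, via arylacetaldehyde 5 (not isolated)
Conditions: O3 (ca. 1 equiv, metered), CH2Cl2/MeOH, −78 °C; then NaBH4, −78 °C to rt
Reagents that add atoms: ozone [O-][O+]=O
Why: Ozonolysis of the monosubstituted alkene, which reacts far faster than the silyloxy arene, with reductive NaBH4 work-up should excise the terminal carbon and give the 2-arylethanol without isolating the enolisable aldehyde.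

Step 4
Reactants: 6 2-[2,5-bis(tert-butyldimethylsilyloxy)-3-methylphenyl]ethanol
Product: 7 2-[2,5-bis(tert-butyldimethylsilyloxy)-3-methylphenyl]ethyl N,N-diisopropylcarbamate
Conditions: i-Pr2NCOCl, Et3N, CH2Cl2, reflux
Reagents that add atoms: N,N-diisopropylcarbamoyl chloride CC(C)N(C(C)C)C(Cl)=O
Why: Carbamate formation on the primary alcohol should install the group that directs and stabilises α-lithiation and later acts as the leaving group.

Step 5
Reactants: 7 2-[2,5-bis(tert-butyldimethylsilyloxy)-3-methylphenyl]ethyl N,N-diisopropylcarbamate; 8 isopropenylboronic acid pinacol ester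
Product: 11 (R)-2-[1-(2,5-bis(tert-butyldimethylsilyloxy)-3-methylphenyl)-3-methylbut-3-en-2-yl]-4,4,5,5-tetramethyl-1,3,2-dioxaborolane, via lithiated carbamate 9 (not isolated), via boronate complex 10 (not isolated)
Conditions: s-BuLi, (−)-sparteine, Et2O, −78 °C, 5 h; 8, −78 °C, 1 h; MgBr2·OEt2, then reflux
Reagents that add atoms: none
Why: Sparteine-mediated asymmetric α-lithiation removes the pro-S hydrogen, the (S)-organolithium 9 is borylated with retention, and the isopropenyl group of 10 migrates from boron to carbon anti to the departing carbamate (lithiation–borylation, 1,2-metallate rearrangement), which should set the (R) C–B stereocentre.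

Step 6
Reactants: 12 geranyl acetate
Product: 13 (2E,6E)-8-hydroxy-3,7-dimethylocta-2,6-dien-1-yl acetate
Conditions: SeO2 (cat.), t-BuOOH, salicylic acid (cat.), CH2Cl2, rt
Reagents that add atoms: selenium dioxide O=[Se]=O (oxygen carrier, regenerated); tert-butyl hydroperoxide CC(C)(C)OO (terminal oxygen source)
Why: Selenium dioxide allylic oxidation (ene reaction, then [2,3]-sigmatropic shift) should hydroxylate the terminal methyl group trans to the chain on the more electron-rich distal alkene, giving the (E)-allylic alcohol and sparing the acetate-deactivated 2,3-alkene.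

Step 7
Reactants: 13 (2E,6E)-8-hydroxy-3,7-dimethylocta-2,6-dien-1-yl acetate
Product: 14 (2E,6E)-8-bromo-3,7-dimethylocta-2,6-dien-1-yl acetate
Conditions: CBr4, PPh3, CH2Cl2, 0 °C
Reagents that add atoms: carbon tetrabromide BrC(Br)(Br)Br
Why: The Appel reaction should convert the primary allylic alcohol into the bromide under neutral conditions without allylic transposition or loss of the acetate.

Step 8
Reactants: 15 hydroxyacetone; 16 ethynylmagnesium bromide
Product: 17 2-methylbut-3-yne-1,2-diol (racemic)
Conditions: 16 (2.5 equiv), THF, 0 °C to rt; aq. NH4Cl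
Reagents that add atoms: none
Why: Grignard 1,2-addition of the acetylide to the ketone (one further equivalent is consumed by the hydroxyl group) should give the tertiary propargylic diol, whose stereocentre is lost on aromatisation in step 10.

Step 9
Reactants: 14 (2E,6E)-8-bromo-3,7-dimethylocta-2,6-dien-1-yl acetate; 17 2-methylbut-3-yne-1,2-diol
Product: 18 (2E,6E)-11,12-dihydroxy-3,7,11-trimethyldodeca-2,6-dien-9-yn-1-yl acetate
Conditions: CuI (10 mol %), K2CO3, n-Bu4NCl, DMF, rt
Reagents that add atoms: none
Why: Copper-catalysed coupling of a terminal alkyne with an allylic halide (the copper acetylide displaces bromide at the unhindered primary carbon) should give the skipped enyne with the (E)-alkene intact.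

Step 10
Reactants: 18 (2E,6E)-11,12-dihydroxy-3,7,11-trimethyldodeca-2,6-dien-9-yn-1-yl acetate
Product: 20 (2E,6E)-3,7-dimethyl-8-(4-methylfuran-2-yl)octa-2,6-dien-1-yl acetate, via dihydrofuranol 19 (not isolated)
Conditions: Ph3PAuCl (1 mol %), AgNTf2 (1 mol %), THF, rt
Reagents that add atoms: none
Why: Cationic monovalent gold activates the alkyne for 5-endo-dig attack of the primary hydroxyl group and the 3-hydroxy-2,3-dihydrofuran 19 loses water to aromatise (cyclodehydration of a 3-alkyne-1,2-diol), which should fix the 2,4-substitution pattern of the furan unambiguously.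

Step 11
Reactants: 20 (2E,6E)-3,7-dimethyl-8-(4-methylfuran-2-yl)octa-2,6-dien-1-yl acetate
Product: 21 (2E,6E)-3,7-dimethyl-8-(4-methylfuran-2-yl)octa-2,6-dien-1-ol
Conditions: K2CO3 (cat.), MeOH, rt
Reagents that add atoms: none
Why: Base-catalysed methanolysis of the acetate (transesterification) should free the allylic alcohol without touching the furan or moving the skipped alkene.

Step 12
Reactants: 21 (2E,6E)-3,7-dimethyl-8-(4-methylfuran-2-yl)octa-2,6-dien-1-ol
Product: 22 (2E,6E)-3,7-dimethyl-8-(4-methylfuran-2-yl)octa-2,6-dienal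
Conditions: activated MnO2, CH2Cl2, rt
Reagents that add atoms: none
Why: MnO2 oxidises allylic alcohols selectively to enals with retention of the (E) geometry and should leave the furan and the isolated alkene untouched.

Step 13
Reactants: 11 (R)-2-[1-(2,5-bis(tert-butyldimethylsilyloxy)-3-methylphenyl)-3-methylbut-3-en-2-yl]-4,4,5,5-tetramethyl-1,3,2-dioxaborolane; 22 (2E,6E)-3,7-dimethyl-8-(4-methylfuran-2-yl)octa-2,6-dienal
Product: 26 2-[(2E,5S,6E,10E)-5-hydroxy-3,7,11-trimethyl-12-(4-methylfuran-2-yl)dodeca-2,6,10-trien-1-yl]-6-methylbenzene-1,4-diol bis(tert-butyldimethylsilyl) ether, via lithium borate 23 (not isolated), via borinic ester 24 (not isolated), via boron alkoxide 25 (not isolated)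
Conditions: 11, n-BuLi (1.1 equiv), THF, −78 °C; TFAA (1.2 equiv), −78 °C; 22, −78 °C to rt; pH 7 buffer
Reagents that add atoms: none
Why: Butyllithium adds to the boron of 11 and TFAA cleaves one B–O bond of borate 23, so that the small, Lewis-acidic borinic ester 24 binds the aldehyde oxygen of 22 and transfers the allyl group through a closed six-membered chair transition state with allylic transposition (new bond from the terminal CH2 of the methallyl unit to the aldehyde carbon, C=C shifting to the former C–B carbon). The closest known reaction type is the E-selective allylboration of aldehydes with α-substituted allyl and β-methallyl pinacol boronic esters through borinic esters made in situ. No ring is closed; the six-membered array exists only in the transition state. The new carbinol stereocentre is controlled by the boron-bearing stereocentre of 11: with the arylmethyl group and the enal residue both equatorial, the (R)-boronate should deliver the allyl unit to one aldehyde face and give the (S)-alcohol (chirality transfer from C–B to C–O). The step needs E geometry at the new trisubstituted alkene, 1,2- and not 1,4-addition to the enal, and no 1,3-boron shift before addition. The unhindered borinic ester removes the pinacol clash that otherwise pushes the α-substituent axial (Z product), the closed transition state enforces carbonyl addition, and −78 °C should suppress borotropic scrambling.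

Step 14
Reactants: 26 2-[(2E,5S,6E,10E)-5-hydroxy-3,7,11-trimethyl-12-(4-methylfuran-2-yl)dodeca-2,6,10-trien-1-yl]-6-methylbenzene-1,4-diol bis(tert-butyldimethylsilyl) ether
Product: 27 2-[(2E,5S,6E,10E)-5-hydroxy-3,7,11-trimethyl-12-(4-methylfuran-2-yl)dodeca-2,6,10-trien-1-yl]-6-methylbenzene-1,4-diol (CNP0172089.1)
Conditions: Bu4NF (2.2 equiv), AcOH (2.2 equiv), degassed THF, 0 °C, argon
Reagents that add atoms: none
Why: Fluoride cleaves aryl silyl ethers rapidly (Si–F bond formation), and acetic acid buffering with exclusion of air should protect the hydroquinone from oxidation and the allylic alcohol from base.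

**Compound list**

1 | 2-allyl-6-methylphenol | C=CCc1cccc(C)c1O | starting material
2 | 2-allyl-6-methyl-1,4-benzoquinone | C=CCC1=CC(=O)C=C(C)C1=O | intermediate
3 | 2-allyl-6-methylbenzene-1,4-diol | C=CCc1cc(O)cc(C)c1O | intermediate
4 | 2-allyl-6-methylbenzene-1,4-diol bis(tert-butyldimethylsilyl) ether | C=CCc1cc(O[Si](C)(C)C(C)(C)C)cc(C)c1O[Si](C)(C)C(C)(C)C | intermediate
5 | 2-[2,5-bis(tert-butyldimethylsilyloxy)-3-methylphenyl]acetaldehyde | O=CCc1cc(O[Si](C)(C)C(C)(C)C)cc(C)c1O[Si](C)(C)C(C)(C)C | intermediate
6 | 2-[2,5-bis(tert-butyldimethylsilyloxy)-3-methylphenyl]ethanol | OCCc1cc(O[Si](C)(C)C(C)(C)C)cc(C)c1O[Si](C)(C)C(C)(C)C | intermediate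
7 | 2-[2,5-bis(tert-butyldimethylsilyloxy)-3-methylphenyl]ethyl N,N-diisopropylcarbamate | CC(C)N(C(C)C)C(=O)OCCc1cc(O[Si](C)(C)C(C)(C)C)cc(C)c1O[Si](C)(C)C(C)(C)C | intermediate
8 | isopropenylboronic acid pinacol ester | CC(=C)B1OC(C)(C)C(C)(C)O1 | starting material
9 | (S)-α-lithiated carbamate of 7 (sparteine complex, ligand not drawn) | [Li][C@@H](Cc1cc(O[Si](C)(C)C(C)(C)C)cc(C)c1O[Si](C)(C)C(C)(C)C)OC(=O)N(C(C)C)C(C)C | intermediate
10 | lithium (S)-[1-carbamoyloxy-2-arylethyl](isopropenyl)pinacolatoborate | [Li+].CC(=C)[B-]1(OC(C)(C)C(C)(C)O1)[C@@H](Cc1cc(O[Si](C)(C)C(C)(C)C)cc(C)c1O[Si](C)(C)C(C)(C)C)OC(=O)N(C(C)C)C(C)C | intermediate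
11 | (R)-2-[1-(2,5-bis(tert-butyldimethylsilyloxy)-3-methylphenyl)-3-methylbut-3-en-2-yl]-4,4,5,5-tetramethyl-1,3,2-dioxaborolane | CC(=C)[C@@H](Cc1cc(O[Si](C)(C)C(C)(C)C)cc(C)c1O[Si](C)(C)C(C)(C)C)B1OC(C)(C)C(C)(C)O1 | intermediate
12 | geranyl acetate | CC(=O)OC/C=C(\C)CCC=C(C)C | starting material
13 | (2E,6E)-8-hydroxy-3,7-dimethylocta-2,6-dien-1-yl acetate | CC(=O)OC/C=C(\C)CC/C=C(\C)CO | intermediate
14 | (2E,6E)-8-bromo-3,7-dimethylocta-2,6-dien-1-yl acetate | CC(=O)OC/C=C(\C)CC/C=C(\C)CBr | intermediate
15 | hydroxyacetone | CC(=O)CO | starting material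
16 | ethynylmagnesium bromide | C#C[Mg]Br | starting material
17 | 2-methylbut-3-yne-1,2-diol (racemic) | C#CC(C)(O)CO | intermediate
18 | (2E,6E)-11,12-dihydroxy-3,7,11-trimethyldodeca-2,6-dien-9-yn-1-yl acetate | CC(=O)OC/C=C(\C)CC/C=C(\C)CC#CC(C)(O)CO | intermediate
19 | (2E,6E)-8-(4-hydroxy-4-methyl-4,5-dihydrofuran-2-yl)-3,7-dimethylocta-2,6-dien-1-yl acetate | CC(=O)OC/C=C(\C)CC/C=C(\C)CC1=CC(C)(O)CO1 | intermediate
20 | (2E,6E)-3,7-dimethyl-8-(4-methylfuran-2-yl)octa-2,6-dien-1-yl acetate | CC(=O)OC/C=C(\C)CC/C=C(\C)Cc1cc(C)co1 | intermediate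
21 | (2E,6E)-3,7-dimethyl-8-(4-methylfuran-2-yl)octa-2,6-dien-1-ol | OC/C=C(\C)CC/C=C(\C)Cc1cc(C)co1 | intermediate
22 | (2E,6E)-3,7-dimethyl-8-(4-methylfuran-2-yl)octa-2,6-dienal | O=C/C=C(\C)CC/C=C(\C)Cc1cc(C)co1 | intermediate
23 | lithium butyl[(R)-1-aryl-3-methylbut-3-en-2-yl]pinacolatoborate (aryl as in 11) | [Li+].CCCC[B-]1(OC(C)(C)C(C)(C)O1)[C@H](Cc1cc(O[Si](C)(C)C(C)(C)C)cc(C)c1O[Si](C)(C)C(C)(C)C)C(C)=C | intermediate
24 | butyl[(R)-1-aryl-3-methylbut-3-en-2-yl]borinic acid ester of pinacol mono(trifluoroacetate) | CCCCB(OC(C)(C)C(C)(C)OC(=O)C(F)(F)F)[C@H](Cc1cc(O[Si](C)(C)C(C)(C)C)cc(C)c1O[Si](C)(C)C(C)(C)C)C(C)=C | intermediate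
25 | O-[butyl(alkoxy)boryl] derivative of 26 (boron alkoxide of the adduct) | C/C(=C\[C@@H](OB(CCCC)OC(C)(C)C(C)(C)OC(=O)C(F)(F)F)C/C(C)=C/Cc1cc(O[Si](C)(C)C(C)(C)C)cc(C)c1O[Si](C)(C)C(C)(C)C)CC/C=C(\C)Cc1cc(C)co1 | intermediate
26 | 2-[(2E,5S,6E,10E)-5-hydroxy-3,7,11-trimethyl-12-(4-methylfuran-2-yl)dodeca-2,6,10-trien-1-yl]-6-methylbenzene-1,4-diol bis(tert-butyldimethylsilyl) ether | C/C(=C\[C@@H](O)C/C(C)=C/Cc1cc(O[Si](C)(C)C(C)(C)C)cc(C)c1O[Si](C)(C)C(C)(C)C)CC/C=C(\C)Cc1cc(C)co1 | intermediate
27 | 2-[(2E,5S,6E,10E)-5-hydroxy-3,7,11-trimethyl-12-(4-methylfuran-2-yl)dodeca-2,6,10-trien-1-yl]-6-methylbenzene-1,4-diol | C/C(=C\[C@@H](O)C/C(C)=C/Cc1cc(O)cc(C)c1O)CC/C=C(\C)Cc1cc(C)co1 | target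

**Step count**

Total steps: 14. Longest linear sequence: 8 steps (6, 7, 9, 10, 11, 12, 13, 14, from geranyl acetate); the arene branch is 5 steps before the union.

**Steps most likely to fail**

Step 13. The chair with the arylmethyl group axial may compete and erode the alkene geometry, or the borinic ester may undergo a 1,3-boron shift before it meets the aldehyde, which would scramble regiochemistry and chirality transfer. The fallback sets out from 6 and comes back at 26, with the alkene geometry fixed before the coupling and the stereocentre set afterwards. Alcohol 6 would be oxidised with Dess–Martin periodinane to aldehyde 5 and condensed with ethyl 2-(triphenylphosphoranylidene)propanoate (Wittig reaction) to the (E)-enoate F1. DIBAL-H reduction would give the (E)-allylic alcohol F2, and MsCl/Et3N then LiCl the (E)-allylic chloride F3. Activated barium (from BaI2 and lithium biphenylide, THF, −78 °C) would convert F3 into the allylbarium reagent, which adds to enal 22 at its α-carbon with retention of the (E) geometry to give the racemic alcohol F4. Buffered Dess–Martin oxidation would give the dienone F5, and Corey–Bakshi–Shibata reduction with the (R)-oxazaborolidine and catecholborane (alkenyl group as the larger substituent) should return the (S)-alcohol 26.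

Step 5. During the long lithiation the base may instead deprotonate the benzylic position or trigger oxygen-to-carbon silyl migration, or the isopropenyl group may migrate incompletely, lowering yield or enantiomeric purity. The fallback sets out from 4 and comes back at 10, building the C–B stereocentre by catalysis on the aldehyde. Ozonolysis of 4 with dimethyl sulfide work-up would give aldehyde 5 as an isolated compound. Copper-catalysed enantioselective borylation of the aldehyde (CuCl, monovalent copper, with the DTBM-SEGPHOS enantiomer that delivers the (S) centre, KOt-Bu, B2pin2, MeOH) would give the (S)-α-hydroxy boronate F6, trapped in the same flask with i-Pr2NCOCl as the (S)-α-carbamoyloxy boronate F7. Addition of isopropenyllithium (from 2-bromopropene and t-BuLi) at −78 °C would form boronate complex 10, which continues to 11 as in step 5.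

Step 9. The copper acetylide may attack the internal allylic terminus (allylic transposition), or the unprotected diol may be O-alkylated, giving regioisomeric or etherified material. The fallback sets out from 14 and comes back at 21, taking the furan from a butenolide of fixed substitution. 3-Methylfuran-2(5H)-one would be silylated (TMSCl, Et3N) to 3-methyl-2-(trimethylsilyloxy)furan F8. Its silver trifluoroacetate (AgOCOCF3) promoted alkylation with bromide 14 at the 5-position (CH2Cl2, −78 °C) would give the butenolide F9. DIBAL-H would reduce the lactone to the lactol and cleave the acetate, giving the lactol alcohol F10, and a mildly acidic work-up would dehydrate it to the furan alcohol 21.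

Further compounds
F1 | step 13 | ethyl (E)-4-[2,5-bis(tert-butyldimethylsilyloxy)-3-methylphenyl]-2-methylbut-2-enoate | CCOC(=O)/C(C)=C/Cc1cc(O[Si](C)(C)C(C)(C)C)cc(C)c1O[Si](C)(C)C(C)(C)C
F2 | step 13 | (E)-4-[2,5-bis(tert-butyldimethylsilyloxy)-3-methylphenyl]-2-methylbut-2-en-1-ol | OC/C(C)=C/Cc1cc(O[Si](C)(C)C(C)(C)C)cc(C)c1O[Si](C)(C)C(C)(C)C
F3 | step 13 | (E)-4-[2,5-bis(tert-butyldimethylsilyloxy)-3-methylphenyl]-1-chloro-2-methylbut-2-ene | ClC/C(C)=C/Cc1cc(O[Si](C)(C)C(C)(C)C)cc(C)c1O[Si](C)(C)C(C)(C)C
F4 | step 13 | racemic form of 26 (carbinol centre unassigned) | C/C(=C\C(O)C/C(C)=C/Cc1cc(O[Si](C)(C)C(C)(C)C)cc(C)c1O[Si](C)(C)C(C)(C)C)CC/C=C(\C)Cc1cc(C)co1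
F5 | step 13 | (2E,6E,10E)-1-[2,5-bis(tert-butyldimethylsilyloxy)-3-methylphenyl]-3,7,11-trimethyl-12-(4-methylfuran-2-yl)dodeca-2,6,10-trien-5-one | C/C(=C\C(=O)C/C(C)=C/Cc1cc(O[Si](C)(C)C(C)(C)C)cc(C)c1O[Si](C)(C)C(C)(C)C)CC/C=C(\C)Cc1cc(C)co1
F6 | step 5 | (S)-2-[2,5-bis(tert-butyldimethylsilyloxy)-3-methylphenyl]-1-(4,4,5,5-tetramethyl-1,3,2-dioxaborolan-2-yl)ethanol | O[C@H](Cc1cc(O[Si](C)(C)C(C)(C)C)cc(C)c1O[Si](C)(C)C(C)(C)C)B1OC(C)(C)C(C)(C)O1
F7 | step 5 | (S)-2-[2,5-bis(tert-butyldimethylsilyloxy)-3-methylphenyl]-1-(4,4,5,5-tetramethyl-1,3,2-dioxaborolan-2-yl)ethyl N,N-diisopropylcarbamate | CC(C)N(C(C)C)C(=O)O[C@H](Cc1cc(O[Si](C)(C)C(C)(C)C)cc(C)c1O[Si](C)(C)C(C)(C)C)B1OC(C)(C)C(C)(C)O1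
F8 | step 9 | 3-methyl-2-(trimethylsilyloxy)furan | Cc1ccoc1O[Si](C)(C)C
F9 | step 9 | (2E,6E)-3,7-dimethyl-8-(4-methyl-5-oxo-2,5-dihydrofuran-2-yl)octa-2,6-dien-1-yl acetate (racemic) | CC(=O)OC/C=C(\C)CC/C=C(\C)CC1OC(=O)C(C)=C1
F10 | step 9 | 5-[(2E,6E)-8-hydroxy-2,6-dimethylocta-2,6-dien-1-yl]-3-methyl-2,5-dihydrofuran-2-ol | OC/C=C(\C)CC/C=C(\C)CC1OC(O)C(C)=C1
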